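(The runs stem from a simulated flask for substances that don't exist; scatter was added.)

Amounts come first. Every target molecule, free or bound in side product, has taken up one coupling partner, so the coupled amount C = target + half the side product (in percent of substrate charged) counts the partner that reached product.

| flask | substrate | coupling partner | remark | time |
|---|---|---|---|---|
| eta | 0.050 M | 0.025 M | run made earlier |  |
| alpha | 0.034 M | 0.025 M | run made earlier |  |
| delta | 0.075 M | 0.025 M | run made earlier |  |
| epsilon | 0.050 M | 0.038 M | run made earlier |  |
| spring | 0.050 M (fed, over 2.0 h) | 0.0250 M | all else is in the flask from the start; the feed brings no volume worth counting | 10 h |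
| autumn | 0.050 M | 0.0250 M | everything together at the start | 10 h |
| noon | 0.050 M (in portions, 2, over 8.0 h) | 0.0250 M | first portion at the start, last at 8.0 h | 10 h |
| dusk | 0.050 M | 0.0250 M (fed, over 8.0 h) | all else is in the flask from the start; the feed brings no volume worth counting | 10 h |
| dawn | 0.050 M (fed, over 8.0 h) | 0.0250 M | all else is in the flask from the start; the feed brings no volume worth counting | 10 h |

| run | time / h | side product / % | target / % |
|---|---|---|---|
| eta | 0.500 | 0 | 0 |
| eta | 0.833 | 0 | 0 |
| eta | 1.50 | 0 | 5.7 |
| eta | 3.00 | 12.9 | 22.2 |
| eta | 6.00 | 30.9 | 13.8 |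
| alpha | 1.33 | 0 | 1.3 |
| alpha | 2.50 | 1.6 | 6.8 |
| alpha | 4.00 | 8.6 | 18.4 |
| alpha | 5.00 | 14.9 | 18.7 |
| alpha | 6.00 | 19.5 | 17.5 |
| delta | 0.500 | 2.5 | 0 |
| delta | 0.833 | 0.3 | 3.2 |
| delta | 1.50 | 7.4 | 18.0 |
| delta | 3.00 | 19.7 | 13.3 |
| delta | 6.00 | 34.3 | 4.3 |
| epsilon | 0.500 | 1.8 | 0 |
| epsilon | 1.50 | 7.2 | 41.2 |
| epsilon | 3.00 | 22.1 | 39.2 |
| epsilon | 4.00 | 31.9 | 37.7 |
| epsilon | 6.00 | 42.5 | 32.7 |

(scatter of a reading: 1 percentage point)

- in percentages every species weighs as the substrate in it: one side product counts as two

- the flask with the highest amount of side product, in percent of the substrate charged ("all alike" if they lie within 1.5 percentage points) (spring / autumn / noon / dusk / dawn / all alike)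
- final side product, as a percentage of the substrate charged, in spring
- final side product, as a percentage of the substrate charged, in autumn
- final side product, as a percentage of the substrate charged, in noon
- final side product, as a percentage of the substrate charged, in dusk
- final side product, as a percentage of the substrate charged, in dawn

The eta run has the same charge as autumn, so its readings stand for autumn's curve up to 6.00 h. Eta's target starts flat, reading 0% at 0.833 h, and the knee lies near 1.50 h. Eta's target reads 22.2% at 3.00 h, and eta's side product crosses it before 6.00 h, where eta reads C = 29.2%, or 0.0146 M. Of 0.025 M charged, 0.0104 M is then missing. Read as a first-order loss up to the knee, this gives the partner loss rate λ = 0.357 h⁻¹, so on this reading a fraction e^(−λt) of the partner survives to a knee at time t. In the alpha run the same λ puts the knee at 2.78 h, and alpha's target reads 6.8% at 2.50 h.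

Between 3.00 h and 6.00 h, eta's target readings fall at 0.158 h⁻¹. My reckoning holds that rate on to 10 h, which gives autumn an estimated 7.32% of target and 43.8% of side product, on the way to a level of twice C, 58.4%. My reckoning for dawn assumes no knee before its feed ends. Then λ gives a surviving fraction of 5.73% of dawn's partner after 8.0 h, and that much partner, coupled and turned to side product, reckons at 5.73% of side product.

The forecast answers autumn and gives spring 38%, autumn 42%, noon 24%, dusk 27% and dawn 24%. For noon and dawn it reasons that “substrate stays low during the window when target is present”. The two part at dawn, 5.73% here against 24% there.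

At 10 h the flasks hold side product: spring 24.0%, autumn 41.7%, noon 10.9%, dusk 24.2%, dawn 0.813%. Autumn stands highest.

    substrate + coupling partner + target → 2 target (k = 6100 M⁻² h⁻¹)
    substrate + coupling partner → target (k = 0.00320 M⁻¹ h⁻¹)
    substrate + target → side product (k = 5.90 M⁻¹ h⁻¹)
    coupling partner → decomposed reagent (k = 0.310 h⁻¹)
    coupling partner → decomposition product (k = 2.20 × 10⁻⁴ h⁻¹)

Dawn held 7.70% of its coupling partner at 8.00 h, against 5.73% from λ. The neighbouring flask is autumn with 0.043 M of coupling partner. Scaling eta's knee inversely with the partner charge puts its take-off at 0.872 h. Then λ leaves 0.0315 M, which is C = 63.0%. At 10.0 h that flask holds target 33.9% and side product 54.1%, so its C is 60.9%.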